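**Retrosynthetic overview**
1. Rings A, B and C and the C2 stereocentre are bought intact as (2S)-liquiritigenin 1. No ring is formed in the route, which only adds the carbon substituents at C8, C5′ and C3′.
2. C8- and C5′-prenyl groups: one double aromatic Claisen rearrangement, set up by O-tert-prenylation with carbonate 2 (gives 3), ring-B bromination with NBS 4 (gives 5) and a second O-tert-prenylation (gives 6, heated through 7 and 8 to aryl bromide 9).
3. Carbinol stereocentre: bought in methyl (R)-glycidate 10, carried through MeMgCl 11 addition (through ketone 12 to epoxy alcohol 13) and dehydration to vinyl epoxide 14, whose oxirane is the one present in 10.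
4. Key disconnection, last step: the C3′–CH2 bond, made by a blue-light cobalt/nickel coupling of 9 with 14, which gives the unprotected target 15 directly.

Assumption: 1 is bought as the natural (2S) enantiomer (enantiopurity checked by chiral HPLC), 2 and 10 (L-serine-derived) are catalogue items, and ring B is numbered so that the hydroxybutenyl chain sits at C3′.

**Route**

Step 1
Reactants: 1 (2S)-liquiritigenin; 2 tert-butyl (2-methylbut-3-en-2-yl) carbonate
Product: 3 (2S)-2-(4-hydroxyphenyl)-7-[(2-methylbut-3-en-2-yl)oxy]-2,3-dihydro-4H-chromen-4-one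
Conditions: 2 (1.05 equiv), Pd(PPh3)4 (2 mol %), 4 Å MS, THF, 0 °C, 1 h
Reagents that add atoms: tert-butyl (2-methylbut-3-en-2-yl) carbonate, C=CC(C)(C)OC(=O)OC(C)(C)C
Why: Palladium-catalysed decarboxylative allylic etherification (Tsuji–Trost type) without added base, in which the tert-butoxide released from 2 deprotonates the more acidic vinylogous-acid 7-OH (pKa about 7.5 against about 10 for 4′-OH) and that phenoxide attacks the more substituted end of the π-prenyl palladium cation to give the kinetic tertiary ether, while the base-labile C2 centre (S, bought in 1) is left alone.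

Step 2
Reactants: 3 (2S)-2-(4-hydroxyphenyl)-7-[(2-methylbut-3-en-2-yl)oxy]-2,3-dihydro-4H-chromen-4-one; 4 N-bromosuccinimide
Product: 5 (2S)-2-(3-bromo-4-hydroxyphenyl)-7-[(2-methylbut-3-en-2-yl)oxy]-2,3-dihydro-4H-chromen-4-one
Conditions: NBS (1.0 equiv), i-Pr2NH (10 mol %), CH2Cl2, −40 → 0 °C
Reagents that add atoms: N-bromosuccinimide, O=C1CCC(=O)N1Br
Why: Amine-catalysed ortho-bromination of a free phenol (electrophilic aromatic substitution through the N-bromoamine and the hydrogen-bonded phenol), selective because only ring B still has a free OH, its para position is blocked and ring A is an acyl-conjugated, sterically shielded aryl ether, so one bromine enters at C3′ and no stereocentre is touched.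

Step 3
Reactants: 5 (2S)-2-(3-bromo-4-hydroxyphenyl)-7-[(2-methylbut-3-en-2-yl)oxy]-2,3-dihydro-4H-chromen-4-one; 2 tert-butyl (2-methylbut-3-en-2-yl) carbonate
Product: 6 (2S)-2-{3-bromo-4-[(2-methylbut-3-en-2-yl)oxy]phenyl}-7-[(2-methylbut-3-en-2-yl)oxy]-2,3-dihydro-4H-chromen-4-one
Conditions: 2 (1.3 equiv), Pd(PPh3)4 (2 mol %), 4 Å MS, THF, 0 °C, stopped at full conversion (about 45 min)
Reagents that add atoms: tert-butyl (2-methylbut-3-en-2-yl) carbonate, C=CC(C)(C)OC(=O)OC(C)(C)C
Why: The same Tsuji–Trost decarboxylative etherification on the now more acidic ortho-bromophenol, where the aryl bromide does not undergo oxidative addition to the triphenylphosphine catalyst at 0 °C and the short contact time keeps the ring-A tertiary ether from being ionised and isomerised.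

Step 4
Reactants: 6 (2S)-2-{3-bromo-4-[(2-methylbut-3-en-2-yl)oxy]phenyl}-7-[(2-methylbut-3-en-2-yl)oxy]-2,3-dihydro-4H-chromen-4-one
Product: 9 (2S)-2-[3-bromo-4-hydroxy-5-(3-methylbut-2-en-1-yl)phenyl]-7-hydroxy-8-(3-methylbut-2-en-1-yl)-2,3-dihydro-4H-chromen-4-one, via ring-A-rearranged monoether 7 (not isolated), via ring-B-rearranged monoether 8 (not isolated)
Conditions: degassed o-xylene (0.05 M), 135 °C, sealed tube, 3 h
Reagents that add atoms: none
Why: Two aromatic Claisen ([3,3]-sigmatropic) rearrangements followed by tautomerisation, in which ring B can only shift to its single free ortho carbon C5′ and ring A shifts to C8 (the carbon between the two oxygens, the usual outcome for 7-allyloxychroman-4-ones through bond fixation), each tertiary ether delivering a linear 3-methylbut-2-enyl group in neutral solvent so that C2 is not epimerised.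

Step 5
Reactants: 10 methyl (2R)-oxirane-2-carboxylate; 11 methylmagnesium chloride
Product: 13 2-[(2R)-oxiran-2-yl]propan-2-ol, via methyl ketone 12 (not isolated)
Conditions: MeMgCl (2.2 equiv), THF, −78 → −30 °C; then H2O
Reagents that add atoms: methylmagnesium chloride, C[Mg]Cl
Why: Double Grignard addition to the ester through ketone 12 at low temperature, where carbonyl addition is much faster than opening of the epoxide, so the epoxide C–O stereocentre bought in 10 is not involved and stays (R).

Step 6
Reactants: 13 2-[(2R)-oxiran-2-yl]propan-2-ol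
Product: 14 (2S)-2-(prop-1-en-2-yl)oxirane
Conditions: Martin sulfurane Ph2S[OC(CF3)2Ph]2 (1.1 equiv), CH2Cl2, −20 → 20 °C; fractional distillation (volatile product, kept as a titrated solution)
Reagents that add atoms: none
Why: Martin-sulfurane dehydration of a tertiary alcohol (alkoxysulfurane, E1/E2-type loss under neutral conditions), regiospecific because the only β-hydrogens that can leave without forming an allene oxide are the methyl hydrogens, and stereoretentive because the centre is not involved (the descriptor changes from R to S only through the CIP priority switch).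

Step 7
Reactants: 9 (2S)-2-[3-bromo-4-hydroxy-5-(3-methylbut-2-en-1-yl)phenyl]-7-hydroxy-8-(3-methylbut-2-en-1-yl)-2,3-dihydro-4H-chromen-4-one; 14 (2S)-2-(prop-1-en-2-yl)oxirane
Product: 15 (2S)-7-hydroxy-2-{4-hydroxy-3-[(2R)-2-hydroxy-3-methylbut-3-en-1-yl]-5-(3-methylbut-2-en-1-yl)phenyl}-8-(3-methylbut-2-en-1-yl)-2,3-dihydro-4H-chromen-4-one
Conditions: 14 (3 equiv), (5,10,15,20-tetraphenylporphyrinato)cobalt Co(C44H28N4) (5 mol %), NiBr2(dme) (dme = 1,2-dimethoxyethane, 10 mol %), 4,4′-di-tert-butyl-2,2′-bipyridine (12 mol %), Zn powder (2.5 equiv), NH4Cl (1.5 equiv), NMP, blue LEDs (450 nm), 20 °C, 16 h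
Reagents that add atoms: none
Why: Proposed new method: a light-driven cobalt/nickel cross-electrophile coupling in which zinc-generated monovalent cobalt porphyrin opens the 2-alkenyl oxirane 14 by SN2 attack at its unhindered CH2 (the C–O stereocentre is never touched), blue light homolyses the resulting 2-hydroxyalkyl–cobalt bond, and the primary radical is captured by the aryl–nickel bromide formed from 9 by oxidative addition, so that reductive elimination makes the C3′–CH2 bond with the (R)-carbinol intact, nickel capture being expected to outrun the slow 1,2-vinyl shift of this homoallylic radical; the closest known reaction type is the cobalt-corrin/nickel dual-catalysed, light-promoted, linear-selective arylation of simple terminal epoxides with aryl halides, which has not been shown for an alkenyl epoxide, for stereoretentive use of an enantiopure epoxide, or for an unprotected hindered ortho-bromophenol carrying a base-labile flavanone stereocentre.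

**Compound list**
1 | (2S)-liquiritigenin, (2S)-7-hydroxy-2-(4-hydroxyphenyl)-2,3-dihydro-4H-chromen-4-one | Oc1ccc(cc1)[C@@H]1CC(=O)c2ccc(O)cc2O1 | starting material
2 | tert-butyl (2-methylbut-3-en-2-yl) carbonate | C=CC(C)(C)OC(=O)OC(C)(C)C | starting material
3 | (2S)-2-(4-hydroxyphenyl)-7-[(2-methylbut-3-en-2-yl)oxy]-2,3-dihydro-4H-chromen-4-one | Oc1ccc(cc1)[C@@H]1CC(=O)c2ccc(OC(C)(C)C=C)cc2O1 | intermediate
4 | N-bromosuccinimide | O=C1CCC(=O)N1Br | starting material
5 | (2S)-2-(3-bromo-4-hydroxyphenyl)-7-[(2-methylbut-3-en-2-yl)oxy]-2,3-dihydro-4H-chromen-4-one | Oc1ccc(cc1Br)[C@@H]1CC(=O)c2ccc(OC(C)(C)C=C)cc2O1 | intermediate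
6 | (2S)-2-{3-bromo-4-[(2-methylbut-3-en-2-yl)oxy]phenyl}-7-[(2-methylbut-3-en-2-yl)oxy]-2,3-dihydro-4H-chromen-4-one | C=CC(C)(C)Oc1ccc(cc1Br)[C@@H]1CC(=O)c2ccc(OC(C)(C)C=C)cc2O1 | intermediate
7 | (2S)-2-{3-bromo-4-[(2-methylbut-3-en-2-yl)oxy]phenyl}-7-hydroxy-8-(3-methylbut-2-en-1-yl)-2,3-dihydro-4H-chromen-4-one (ring-A-rearranged monoether) | C=CC(C)(C)Oc1ccc(cc1Br)[C@@H]1CC(=O)c2ccc(O)c(CC=C(C)C)c2O1 | intermediate
8 | (2S)-2-[3-bromo-4-hydroxy-5-(3-methylbut-2-en-1-yl)phenyl]-7-[(2-methylbut-3-en-2-yl)oxy]-2,3-dihydro-4H-chromen-4-one (ring-B-rearranged monoether) | CC(C)=CCc1cc(cc(Br)c1O)[C@@H]1CC(=O)c2ccc(OC(C)(C)C=C)cc2O1 | intermediate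
9 | (2S)-2-[3-bromo-4-hydroxy-5-(3-methylbut-2-en-1-yl)phenyl]-7-hydroxy-8-(3-methylbut-2-en-1-yl)-2,3-dihydro-4H-chromen-4-one | CC(C)=CCc1cc(cc(Br)c1O)[C@@H]1CC(=O)c2ccc(O)c(CC=C(C)C)c2O1 | intermediate
10 | methyl (2R)-oxirane-2-carboxylate, methyl (R)-glycidate | COC(=O)[C@H]1CO1 | starting material
11 | methylmagnesium chloride | C[Mg]Cl | starting material
12 | 1-[(2R)-oxiran-2-yl]ethan-1-one | CC(=O)[C@H]1CO1 | intermediate
13 | 2-[(2R)-oxiran-2-yl]propan-2-ol | CC(C)(O)[C@H]1CO1 | intermediate
14 | (2S)-2-(prop-1-en-2-yl)oxirane | C=C(C)[C@H]1CO1 | intermediate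
15 | (2S)-7-hydroxy-2-{4-hydroxy-3-[(2R)-2-hydroxy-3-methylbut-3-en-1-yl]-5-(3-methylbut-2-en-1-yl)phenyl}-8-(3-methylbut-2-en-1-yl)-2,3-dihydro-4H-chromen-4-one | C=C(C)[C@H](O)Cc1cc([C@@H]2CC(=O)c3ccc(O)c(CC=C(C)C)c3O2)cc(CC=C(C)C)c1O | target

**Count and risks**
Total step count: 7. Longest linear sequence: 5 steps (steps 1, 2, 3, 4 and 7); the epoxide branch (steps 5 and 6) is 2 steps.

Three steps most likely to fail:

Step 7 (the proposed new coupling). Possible failures are SN2′ opening of 14 by cobalt, 1,2-vinyl shift of the radical, protodebromination of 9, or slow oxidative addition of the hindered electron-rich bromophenol. The fallback uses known chemistry and sets out from 9, with the saturated epoxy alcohol 13 as partner. A thermal nickel-catalysed, iodide-co-catalysed reductive coupling of an aryl bromide with a terminal aliphatic epoxide (NiCl2(dme), 2,2′-bipyridine, NaI, Mn, Et3N·HCl, DMPU, 25 °C) opens 13 at CH2 through its iodohydrin, with no alkene near the radical, and gives the tertiary-alcohol diol F1. Silylation of both phenols and the secondary alcohol (Et3SiCl, imidazole, DMF, 0 °C) gives the tris(triethylsilyl) ether F2. Its free tertiary alcohol is dehydrated with Burgess reagent (methyl N-(triethylammoniosulfonyl)carbamate, toluene, 50 °C) to the silylated isopropenyl compound F3. HF·pyridine in THF at 0 °C removes the three silyl groups, and the fallback comes back to the route at 15.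

Step 6 (dehydration next to an epoxide, volatile product). The fallback sets out from 10 and replaces dehydration by carbonyl olefination. Amidation of 10 (MeNHOMe·HCl, i-PrMgCl, THF, −20 °C) gives the Weinreb amide F4. One equivalent of MeMgCl at −78 °C gives ketone 12, here isolated. Wittig methylenation (Ph3PCH3Br, KN(SiMe3)2, THF, −78 → 0 °C) then comes back to the route at 14.

Step 3 (second palladium etherification). Zerovalent palladium may ionise the ring-A tertiary ether already present and return the linear prenyl ether, or the hindered bromophenol may react sluggishly. The fallback sets out from 5 and builds the ether from an alkyne without palladium–allyl chemistry. Copper-catalysed propargylation with 3-chloro-3-methylbut-1-yne (CuCl2·2H2O 1 mol %, DBU, MeCN, 0 °C) gives the 1,1-dimethylpropargyl ether F5. Semi-hydrogenation (H2 1 atm, Pd/CaCO3 poisoned with Pb(OAc)2, quinoline, EtOAc, stopped after one equivalent) comes back to the route at 6.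

**Further compounds**
F1 | step 7 | (2S)-2-{3-[(2R)-2,3-dihydroxy-3-methylbutyl]-4-hydroxy-5-(3-methylbut-2-en-1-yl)phenyl}-7-hydroxy-8-(3-methylbut-2-en-1-yl)-2,3-dihydro-4H-chromen-4-one | CC(C)(O)[C@H](O)Cc1cc([C@@H]2CC(=O)c3ccc(O)c(CC=C(C)C)c3O2)cc(CC=C(C)C)c1O
F2 | step 7 | (2S)-2-{3-[(2R)-3-hydroxy-3-methyl-2-(triethylsilyloxy)butyl]-5-(3-methylbut-2-en-1-yl)-4-(triethylsilyloxy)phenyl}-8-(3-methylbut-2-en-1-yl)-7-(triethylsilyloxy)-2,3-dihydro-4H-chromen-4-one | CC(C)(O)[C@H](O[Si](CC)(CC)CC)Cc1cc([C@@H]2CC(=O)c3ccc(O[Si](CC)(CC)CC)c(CC=C(C)C)c3O2)cc(CC=C(C)C)c1O[Si](CC)(CC)CC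
F3 | step 7 | (2S)-2-{3-[(2R)-3-methyl-2-(triethylsilyloxy)but-3-en-1-yl]-5-(3-methylbut-2-en-1-yl)-4-(triethylsilyloxy)phenyl}-8-(3-methylbut-2-en-1-yl)-7-(triethylsilyloxy)-2,3-dihydro-4H-chromen-4-one | C=C(C)[C@H](O[Si](CC)(CC)CC)Cc1cc([C@@H]2CC(=O)c3ccc(O[Si](CC)(CC)CC)c(CC=C(C)C)c3O2)cc(CC=C(C)C)c1O[Si](CC)(CC)CC
F4 | step 6 | (2R)-N-methoxy-N-methyloxirane-2-carboxamide | CON(C)C(=O)[C@H]1CO1
F5 | step 3 | (2S)-2-{3-bromo-4-[(2-methylbut-3-yn-2-yl)oxy]phenyl}-7-[(2-methylbut-3-en-2-yl)oxy]-2,3-dihydro-4H-chromen-4-one | C#CC(C)(C)Oc1ccc(cc1Br)[C@@H]1CC(=O)c2ccc(OC(C)(C)C=C)cc2O1
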